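# Proposed synthesis of CNP0408176.0 by double methyl addition to a 6-bromodihydrocoumarin

## The problem

Target 21 is a dihydrochalcone whose ring A is the benzene ring of a 2,2-dimethylchroman: C6 carries the 3-arylpropanoyl chain, C5 and C7 carry free hydroxyls flanking the ketone, C8 is unsubstituted, and the pyran oxygen sits on C8a, para to C6. The chain ends in ring B, which has a hydroxyl at C3, a methoxy group at C4 and a 3-methylbut-2-enyl (prenyl) group at C5. There is no stereocentre and no configured double bond, so the difficulties are regiochemistry and chemoselectivity only. Ring A is a phloroglucinol core with three different carbon neighbours. Acylation or prenylation of a 5,7-dioxygenated chroman or of an acylphloroglucinol gives 6- and 8-isomers side by side, and the pyran oxygen must be told apart from the two oxygens that end as hydroxyls. The prenyl alkene does not tolerate strong protic or Lewis acids or catalytic hydrogenation, and the single methyl ether of ring B must survive while three hydroxyls are set free, so ring A should not need a boron halide at the end. The feature that opens the route is C2 of the pyran ring: it bears two methyl groups and the ring oxygen, so it is the carbonyl carbon of a 3,4-dihydrocoumarin after two methyl additions, with C3 and C4 being the α- and β-carbons of acrylic acid. If that lactone is built on a symmetric phenol with bromine para to the hydroxyl, the bromine marks C6 before the pyran ring exists.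

## Retrosynthesis

**21 ⇒ 20.** The last operation should only unmask hydroxyls, so three O–CH2OCH3 bonds are cut and 21 is traced to the tris(methoxymethyl) ether 20. Acetal protection is preferred to methyl ethers on ring A because dilute protic acid removes it without touching the ring B methyl ether, the prenyl alkene or the tertiary ether of the pyran ring. Methyl ethers would call for a boron halide on the complete molecule. The precursor has the same skeleton with every phenol masked. The forward step must be acidic enough for acetal exchange and no stronger.

**20 ⇒ 12 + 18.** The C6–carbonyl bond is cut. Friedel–Crafts or Hoesch acylation of a 5,7-dioxygenated chroman would attack C6 and C8 alike. A metal at C6, placed through the bromine of 12, removes the question. Aryllithium 19, generated from 12, lies between two chelating acetal oxygens, and Weinreb amide 18 stops the addition at the ketone. The cut divides the target into two fragments of similar size. The forward step needs halogen–lithium exchange to outrun butylation, and addition to outrun deprotonation of 18.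

**12 ⇒ 11 ⇒ 10.** No skeletal bond is cut here; the oxygen substituents are exchanged. The early steps run in acid and need methyl ethers, which also decide which oxygen closes the pyran ring. The exchange is placed at bromochroman 10, a small molecule with no alkene and no ketone. The forward steps are a Lewis-acid demethylation that must leave the tertiary pyran ether and the C–Br bond alone, followed by acetal formation on diol 11.

**10 ⇒ 9.** The O1–C2 bond is cut. A tertiary cation at C2 is captured by the phenol oxygen of 9. The opposite cut, O1–C8a, would need a tertiary alkoxide to arylate and is inferior. In 9 the only free ring hydroxyl is the one para to bromine, so the ring can close in one way only. The forward step needs an acid mild enough not to protonate the bromine-bearing carbon, which is flanked by two donors.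

**9 ⇒ 6 + 7 (key disconnection).** Both C2–CH3 bonds are cut, and C2 becomes the carbonyl carbon of lactone 6; two equivalents of methylmagnesium bromide 7 supply the two methyl groups. The neighbouring option, direct acid-catalysed prenylation of phenol 3 with a five-carbon allylic partner, would reach 10 in one step. It is prone to double and O-alkylation, and it keeps the labile bromide in acid for longer. In the lactone route the first C–C bond turns the hydroxyl into an acyloxy group, so annulation stops after one event, and the methyl groups arrive under basic conditions. Precursor 6 has no quaternary carbon. The forward step needs complete double addition and no bromine–magnesium exchange.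

**6 ⇒ 3 + 4.** The C4–C4a bond and the lactone O–C(=O) bond are cut, giving phenol 3 and acrylic acid 4. Phenol 3 is symmetric, so the two ortho carbons are the same and the bromine necessarily ends para to the ring oxygen. Acrylic acid supplies C2, C3 and C4 at the correct oxidation level. The forward reaction is a Friedel–Crafts conjugate addition with lactonisation, passing through acid 5.

**3 ⇒ 1.** The phenolic C–O bond is cut. Brominating the bromine-free analogue of 3 would give ortho and para products. Instead the hydroxyl is placed on 2-bromo-1,3-dimethoxybenzene 1 by sterically controlled C–H borylation at its only unhindered position, followed by oxidation of boronate 2.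

**18 ⇒ 17 ⇒ 16 ⇒ 15 ⇒ 14 ⇒ 13.** In ring B the aryl–prenyl bond is cut first, leading to bromide 17. The coupling is placed after hydrogenation of the chain alkene of 16, so the prenyl alkene never meets a reduction. The Cα=Cβ bond of 16 is cut by a Horner–Wadsworth–Emmons disconnection to aldehyde 15, with the Weinreb amide arriving on the phosphonate. The two ether groups of 15 go back through 14 to 3-bromo-4,5-dihydroxybenzaldehyde 13. The forward order follows acidity: the 4-hydroxyl, para to the formyl group and ortho to bromine, is methylated first.

## Roads not taken

**Alternative 1:** Gold-catalysed hydroarylation of a propargyl ether, chromene then saturated.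
- **Cut and key step.** The C4–C4a bond is cut at the chromene oxidation level. The precursor is aryl 1,1-dimethylpropargyl ether A1, in which the whole dihydrochalcone is already assembled. A cationic phosphine–gold catalyst such as (Ph3P)AuNTf2 (monovalent gold) would activate the terminal alkyne, and the ortho carbon of ring A would attack its terminal carbon in a 6-endo hydroarylation to give 2H-chromene A2. The C3=C4 bond is saturated afterwards.
- **Merits.** A1 is symmetric about the acyl axis, so both ortho carbons are the same and the 6- versus 8-acyl question vanishes without a blocking group. The ring is made late on the unprotected skeleton, and the route is clearly shorter than the chosen one.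
- **Weak points.** The step after the key step hydrogenates C3=C4 of A2 in the presence of the prenyl alkene; a product with a reduced side chain differs from 21 by two hydrogens and would be hard to remove. The gold catalyst also binds the electron-rich prenyl alkene and the free phenols, so side-chain hydrofunctionalisation is a conceivable leak. The tertiary propargyl ether must be placed selectively on the 4-hydroxyl of an acylphloroglucinol.
- **Comparison.** In step count and convergence this road is the better one. The chosen plan sets against it that C3 and C4 enter saturated with acrylic acid 4, so no reduction is run while the prenyl group is present, and that no step depends on alkene–alkyne or alkene–alkene selectivity.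

**Alternative 2:** ortho-Quinone methide hetero-Diels–Alder reaction with isobutene.
- **Cut and key step.** The O1–C2 and C3–C4 bonds are cut together. Mannich base A3 would lose its amine on heating to give ortho-quinone methide A4, which adds isobutene A5 in an inverse-demand hetero-Diels–Alder reaction to give chroman aldehyde A6. The aldehyde must then be turned into the ketone by addition of a ring B carbon nucleophile and oxidation.
- **Merits.** The pyran ring forms in one step, with the orientation dictated by the polarised diene (oxygen to the disubstituted carbon). The formyl group marks C6 as the bromine does in 10. The cycloaddition is atom-economical, against three operations (annulation, methyl addition, dehydration) in the chosen plan.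
- **Weak points.** A5 is a gas and an unactivated dienophile, so a sealed vessel and high temperature are needed while A4 is prone to dimerise. The Mannich reaction must occur on a ring deactivated by the para formyl group. The aldehyde needs two steps to become the ketone where aryllithium 19 needs one. A6 also ends with two methyl ethers flanking the future ketone, which is the deprotection problem the chosen plan removes by the exchange 10 → 12 (this road could adopt the same exchange at the same cost).
- **Comparison.** In ring-forming efficiency this road is ahead. The chosen plan answers with bench reagents at ordinary pressure, a halogen handle that couples in one step, and precedented reactions throughout.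

**Alternative 3:** Aryne insertion into a carboxylic acid, installing ketone and flanking phenol.
- **Cut and key step.** The C5–O bond and the C6–carbonyl bond are cut at once. Fluoride-induced elimination of silyl triflate A7 would give aryne A8, which inserts into the carboxyl C–O bond of ring B acid A9. The carboxylate oxygen adds to C5, the aryne carbon remote from the 7-methoxy group, and the aryl anion at C6 takes over the acyl group to give ortho-hydroxyaryl ketone A10.
- **Merits.** This is the most convergent of the four plans. It makes the ketone and its free 5-hydroxyl in one operation under nearly neutral conditions that the prenyl group and the acetal tolerate, and the methoxy group steers the addition in the right sense.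
- **Weak points.** A7 needs a chroman with defined oxygen at C5 and silicon at C6, which is the same substitution problem reached through more steps than bromide 12. C5 of A8 is flanked by the C4 methylene, so attack there is hindered. Acyl transfer competes with simple protonation of the aryl anion, which gives an aryl ester and no C–C bond. The aryne precursor is normally used in excess although it is the costlier partner. A10 still carries the 7-methyl ether, to be cleaved beside a ketone whose chelate is already occupied by the 5-hydroxyl and in the presence of the ring B methyl ether.
- **Comparison.** In bonds formed per step this road is superior. The chosen plan sets against it a coupling that uses the two fragments nearly one to one, and an end game in which all three hydroxyls are released by one mild acetal hydrolysis.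

Key step: step 3

Remark: ring A is carried as its methyl ethers through the acid steps and exchanged for methoxymethyl ethers before the coupling. Diethyl [2-(methoxy(methyl)amino)-2-oxoethyl]phosphonate and tributyl(3-methylbut-2-enyl)stannane are taken as purchased reagents.

## Route

Step 1
Reactants: 1 2-bromo-1,3-dimethoxybenzene
Product: 3 4-bromo-3,5-dimethoxyphenol, via pinacol arylboronate 2 (not isolated)
Conditions: [Ir(OMe)(cod)]2 (1.5 mol%), 4,4'-di-tert-butyl-2,2'-bipyridine (3 mol%), B2pin2, THF, 80 °C; then KHSO5 (as Oxone, 2KHSO5·KHSO4·K2SO4), acetone/H2O, 0 °C → rt
Reagents that add atoms: bis(pinacolato)diboron, CC1(C)OB(OC1(C)C)B1OC(C)(C)C(C)(C)O1 (boron of 2); potassium peroxymonosulfate, [K+].[O-]S(=O)(=O)OO (hydroxyl oxygen of 3)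
Why: Iridium-catalysed aromatic C–H borylation is governed by sterics, and C5 of 1 is the only C–H bond with no ortho substituent, so boron should enter para to bromine while the C–Br bond stays intact. Oxidation of the C–B bond of 2 with peroxymonosulfate (one-pot borylation–oxidation) then gives the phenol at the same carbon.

Step 2
Reactants: 3 4-bromo-3,5-dimethoxyphenol; 4 acrylic acid
Product: 6 6-bromo-5,7-dimethoxychroman-2-one, via hydroxyaryl propanoic acid 5 (not isolated)
Conditions: Amberlyst-15 (sulfonic acid resin), toluene, reflux, Dean–Stark trap
Reagents that add atoms: none
Why: Acid-catalysed Friedel–Crafts conjugate addition of the phenol ortho carbon to protonated acrylic acid gives acid 5, which lactonises with loss of water; this is the established phenol–acrylic acid route to 3,4-dihydrocoumarins. The two ortho carbons of 3 are equivalent, and the acyloxy group of 6 deactivates the ring against a second alkylation.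

Step 3
Reactants: 6 6-bromo-5,7-dimethoxychroman-2-one; 7 methylmagnesium bromide
Product: 9 4-bromo-2-(3-hydroxy-3-methylbutyl)-3,5-dimethoxyphenol, via methyl ketone 8 (not isolated)
Conditions: MeMgBr (3.5 equiv), THF, 0 °C → rt; then 1 M aq HCl, 0 °C
Reagents that add atoms: methylmagnesium bromide, C[Mg]Br (the second equivalent, which supplies the second methyl group; the first is reactant 7)
Why: This is a double Grignard addition to a lactone: the first equivalent of 7 adds to the aryl ester carbonyl of 6, and the tetrahedral alkoxide collapses with expulsion of the aryloxide to give the bromomagnesium phenoxide of methyl ketone 8. Ketone 8 is more electrophilic than lactone 6, so a second equivalent of 7 adds as soon as it forms and gives the tertiary alkoxide, which the acid quench converts into 9; the product thus holds two methyl carbons from two molecules of the reagent. The closest known reaction is the conversion of 3,4-dihydrocoumarin itself into 2-(3-hydroxy-3-methylbutyl)phenol with excess methyl Grignard reagent, the classical entry to 2,2-dimethylchromans. Both C2–CH3 bonds of the future pyran ring form here; no ring closes and no stereocentre arises, because the new carbinol carbon carries two identical methyl groups. The step needs complete double addition without bromine–magnesium exchange and without stalling at 8 through enolisation. An excess of reagent, the higher reactivity of the ketone, and the slow exchange of an unactivated aryl bromide with an alkyl Grignard reagent at or below room temperature should secure this. The two methyl ethers are untouched, so the liberated phenol is the only free hydroxyl on the ring and fixes which oxygen closes the ring in step 4.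

Step 4
Reactants: 9 4-bromo-2-(3-hydroxy-3-methylbutyl)-3,5-dimethoxyphenol
Product: 10 6-bromo-5,7-dimethoxy-2,2-dimethylchroman
Conditions: TsOH·H2O (10 mol%), toluene, 80 °C
Reagents that add atoms: none
Why: Acid-catalysed cyclodehydration: ionisation of the tertiary alcohol gives a tertiary cation that the phenol oxygen traps to close the six-membered ring, the standard closure of 2-(3-hydroxy-3-methylbutyl)phenols to 2,2-dimethylchromans. Only the hydroxyl para to bromine is free, so O1 is fixed and the bromine ends at C6.

Step 5
Reactants: 10 6-bromo-5,7-dimethoxy-2,2-dimethylchroman
Product: 11 6-bromo-2,2-dimethylchroman-5,7-diol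
Conditions: BBr3 (3 equiv), CH2Cl2, −78 → 0 °C; then H2O
Reagents that add atoms: none
Why: Aryl methyl ether cleavage with BBr3 proceeds by coordination at oxygen and bromide attack at the methyl carbon. The 2,2-dimethylpyran ether of chromans of the tocopherol and cannabinoid type is known to survive this reagent at low temperature, and the aryl bromide is not affected.

Step 6
Reactants: 11 6-bromo-2,2-dimethylchroman-5,7-diol
Product: 12 6-bromo-5,7-bis(methoxymethoxy)-2,2-dimethylchroman
Conditions: NaH (2.4 equiv), MOMCl (2.4 equiv), DMF, 0 °C → rt
Reagents that add atoms: chloromethyl methyl ether, COCCl (two equivalents, one for each phenol oxygen)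
Why: Williamson-type O-alkylation of the bis-phenoxide, as used for 2-bromoresorcinol. The acetals are stable to organolithium reagents, stabilise the aryllithium between them and are removed by dilute protic acid.

Step 7
Reactants: 13 3-bromo-4,5-dihydroxybenzaldehyde
Product: 14 3-bromo-5-hydroxy-4-methoxybenzaldehyde
Conditions: MeI (1.1 equiv), Li2CO3 (1.2 equiv), DMF, 40 °C
Reagents that add atoms: iodomethane, CI
Why: Regioselective mono-O-methylation: the 4-hydroxyl, para to the formyl group and ortho to bromine, is the more acidic, so one equivalent of a weak base forms and alkylates only its phenoxide. This follows the known selective 4-O-alkylation of 3,4-dihydroxybenzaldehydes.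

Step 8
Reactants: 14 3-bromo-5-hydroxy-4-methoxybenzaldehyde
Product: 15 3-bromo-4-methoxy-5-(methoxymethoxy)benzaldehyde
Conditions: MOMCl (1.5 equiv), i-Pr2NEt (2 equiv), CH2Cl2, 0 °C → rt
Reagents that add atoms: chloromethyl methyl ether, COCCl
Why: Standard acetal protection of the remaining phenol; the group withstands the olefination base, hydrogenation, palladium coupling and the aryllithium, and leaves with the ring A acetals in step 13.

Step 9
Reactants: 15 3-bromo-4-methoxy-5-(methoxymethoxy)benzaldehyde
Product: 16 (E)-3-[3-bromo-4-methoxy-5-(methoxymethoxy)phenyl]-N-methoxy-N-methylprop-2-enamide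
Conditions: (EtO)2P(O)CH2C(O)N(OMe)Me, NaH, THF, 0 °C → rt
Reagents that add atoms: diethyl [2-(methoxy(methyl)amino)-2-oxoethyl]phosphonate, CCOP(=O)(CC(=O)N(C)OC)OCC
Why: Horner–Wadsworth–Emmons olefination with a stabilised phosphonate anion gives the E-configured unsaturated Weinreb amide and brings in the two chain carbons and the acyl-transfer group in one step. The alkene geometry is immaterial because the bond is hydrogenated next.

Step 10
Reactants: 16 (E)-3-[3-bromo-4-methoxy-5-(methoxymethoxy)phenyl]-N-methoxy-N-methylprop-2-enamide
Product: 17 3-[3-bromo-4-methoxy-5-(methoxymethoxy)phenyl]-N-methoxy-N-methylpropanamide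
Conditions: H2 (1 atm), RhCl(PPh3)3 (5 mol%), toluene/EtOH 1:1, rt → 40 °C
Reagents that add atoms: none
Why: Homogeneous hydrogenation with RhCl(PPh3)3 (monovalent rhodium) reduces the disubstituted conjugated alkene without inserting into the aryl C–Br bond or cleaving the N–O bond, both of which are at risk over Pd/C. It is run before the prenyl group exists, so no alkene selectivity is required.

Step 11
Reactants: 17 3-[3-bromo-4-methoxy-5-(methoxymethoxy)phenyl]-N-methoxy-N-methylpropanamide
Product: 18 N-methoxy-3-[4-methoxy-3-(methoxymethoxy)-5-(3-methylbut-2-enyl)phenyl]-N-methylpropanamide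
Conditions: Bu3SnCH2CH=CMe2 (1.5 equiv), Pd(PPh3)4 (5 mol%), DMF, 100 °C
Reagents that add atoms: tributyl(3-methylbut-2-enyl)stannane, CCCC[Sn](CCCC)(CCCC)CC=C(C)C
Why: Stille cross-coupling: zerovalent palladium adds oxidatively to the aryl bromide, the prenyl group is transferred from tin mainly through its tin-bearing carbon, and reductive elimination gives the linear 3-methylbut-2-enyl arene. The Weinreb amide and the acetal are inert under these neutral conditions.

Step 12
Reactants: 12 6-bromo-5,7-bis(methoxymethoxy)-2,2-dimethylchroman; 18 N-methoxy-3-[4-methoxy-3-(methoxymethoxy)-5-(3-methylbut-2-enyl)phenyl]-N-methylpropanamide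
Product: 20 1-[5,7-bis(methoxymethoxy)-2,2-dimethylchroman-6-yl]-3-[4-methoxy-3-(methoxymethoxy)-5-(3-methylbut-2-enyl)phenyl]propan-1-one, via aryllithium 19 (not isolated)
Conditions: 12 (1.2 equiv), n-BuLi (1.2 equiv), THF, −78 °C; then 18 (1.0 equiv), −78 → 0 °C; then AcOH, 0 °C
Reagents that add atoms: n-butyllithium, [Li]CCCC (supplies only the lithium of 19)
Why: Bromine–lithium exchange at −78 °C gives aryllithium 19, stabilised by the two flanking acetal oxygens. Its addition to Weinreb amide 18 forms a chelated tetrahedral adduct that cannot add a second time and releases the ketone on protonation (Weinreb ketone synthesis). The site of the new C–C bond is fixed by the bromine.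

Step 13
Reactants: 20 1-[5,7-bis(methoxymethoxy)-2,2-dimethylchroman-6-yl]-3-[4-methoxy-3-(methoxymethoxy)-5-(3-methylbut-2-enyl)phenyl]propan-1-one
Product: 21 1-(5,7-dihydroxy-2,2-dimethylchroman-6-yl)-3-[3-hydroxy-4-methoxy-5-(3-methylbut-2-enyl)phenyl]propan-1-one
Conditions: 3 M aq HCl, MeOH, 50 °C
Reagents that add atoms: none
Why: Acid-catalysed acetal exchange with methanol removes all three methoxymethyl groups, those ortho to the ketone fastest. The ring B methyl ether and the tertiary pyran ether should survive, as should the prenyl alkene, which has no ortho hydroxyl to cyclise onto at this acid strength.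

## Compound list

1 | 2-bromo-1,3-dimethoxybenzene | COc1cccc(OC)c1Br | starting material
2 | 2-(4-bromo-3,5-dimethoxyphenyl)-4,4,5,5-tetramethyl-1,3,2-dioxaborolane | COc1cc(B2OC(C)(C)C(C)(C)O2)cc(OC)c1Br | intermediate (not isolated)
3 | 4-bromo-3,5-dimethoxyphenol | COc1cc(O)cc(OC)c1Br | intermediate
4 | acrylic acid | C=CC(=O)O | starting material
5 | 3-(3-bromo-6-hydroxy-2,4-dimethoxyphenyl)propanoic acid | OC(=O)CCc1c(O)cc(OC)c(Br)c1OC | intermediate (not isolated)
6 | 6-bromo-5,7-dimethoxychroman-2-one | O=C1CCc2c(OC)c(Br)c(OC)cc2O1 | intermediate
7 | methylmagnesium bromide | C[Mg]Br | starting material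
8 | 4-(3-bromo-6-hydroxy-2,4-dimethoxyphenyl)butan-2-one (present as its bromomagnesium phenoxide) | CC(=O)CCc1c(O)cc(OC)c(Br)c1OC | intermediate (not isolated)
9 | 4-bromo-2-(3-hydroxy-3-methylbutyl)-3,5-dimethoxyphenol | CC(C)(O)CCc1c(O)cc(OC)c(Br)c1OC | intermediate
10 | 6-bromo-5,7-dimethoxy-2,2-dimethylchroman | COc1cc2OC(C)(C)CCc2c(OC)c1Br | intermediate
11 | 6-bromo-2,2-dimethylchroman-5,7-diol | CC1(C)CCc2c(O)c(Br)c(O)cc2O1 | intermediate
12 | 6-bromo-5,7-bis(methoxymethoxy)-2,2-dimethylchroman | COCOc1cc2OC(C)(C)CCc2c(OCOC)c1Br | intermediate
13 | 3-bromo-4,5-dihydroxybenzaldehyde | O=Cc1cc(O)c(O)c(Br)c1 | starting material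
14 | 3-bromo-5-hydroxy-4-methoxybenzaldehyde | COc1c(O)cc(C=O)cc1Br | intermediate
15 | 3-bromo-4-methoxy-5-(methoxymethoxy)benzaldehyde | COCOc1cc(C=O)cc(Br)c1OC | intermediate
16 | (E)-3-[3-bromo-4-methoxy-5-(methoxymethoxy)phenyl]-N-methoxy-N-methylprop-2-enamide | COCOc1cc(/C=C/C(=O)N(C)OC)cc(Br)c1OC | intermediate
17 | 3-[3-bromo-4-methoxy-5-(methoxymethoxy)phenyl]-N-methoxy-N-methylpropanamide | COCOc1cc(CCC(=O)N(C)OC)cc(Br)c1OC | intermediate
18 | N-methoxy-3-[4-methoxy-3-(methoxymethoxy)-5-(3-methylbut-2-enyl)phenyl]-N-methylpropanamide | COCOc1cc(CCC(=O)N(C)OC)cc(CC=C(C)C)c1OC | intermediate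
19 | [5,7-bis(methoxymethoxy)-2,2-dimethylchroman-6-yl]lithium | [Li]c1c(OCOC)cc2OC(C)(C)CCc2c1OCOC | intermediate (not isolated)
20 | 1-[5,7-bis(methoxymethoxy)-2,2-dimethylchroman-6-yl]-3-[4-methoxy-3-(methoxymethoxy)-5-(3-methylbut-2-enyl)phenyl]propan-1-one | COCOc1cc(CCC(=O)c2c(OCOC)cc3OC(C)(C)CCc3c2OCOC)cc(CC=C(C)C)c1OC | intermediate
21 | 1-(5,7-dihydroxy-2,2-dimethylchroman-6-yl)-3-[3-hydroxy-4-methoxy-5-(3-methylbut-2-enyl)phenyl]propan-1-one | COc1c(O)cc(CCC(=O)c2c(O)cc3c(c2O)CCC(C)(C)O3)cc1CC=C(C)C | target

## Step count and least certain steps

Total: 13 steps. Longest linear sequence: 8 steps (steps 1–6, 12 and 13). The ring B branch (steps 7–11) has 5 steps and joins at step 12.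

**Step 3 (key step).** The addition may stop after the first methyl group, either because the basic Grignard reagent enolises ketone 8 or because the magnesium phenoxide of 8 precipitates; work-up would then return ketone and not diol. Bromine–magnesium exchange is a remote second possibility. Fallback: setting out from phenol 3, the chroman is made directly by acid-catalysed condensation with 2-methylbut-3-en-2-ol (BF3·OEt2, dioxane, rt), in which C-prenylation ortho to the hydroxyl is followed by ring closure on that hydroxyl. The symmetry of 3 again leaves one possible product, and the route is rejoined at 10. This fallback makes no compound outside the list (entry F0). It is shorter but gives up the self-limiting annulation and risks over-alkylation.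

**Step 2.** Ipso-protonation at the bromine-bearing carbon, which lies para to the hydroxyl and between two methoxy groups, could cause loss or migration of bromine under the hot acid; acrylic acid may also oligomerise. Fallback: setting out from 3, the three carbons are attached without a Friedel–Crafts step. ortho-Formylation (MgCl2, Et3N, paraformaldehyde, MeCN, reflux) gives 3-bromo-6-hydroxy-2,4-dimethoxybenzaldehyde F1. Wittig olefination with Ph3P=CHCO2Et gives ethyl (E)-3-(3-bromo-6-hydroxy-2,4-dimethoxyphenyl)prop-2-enoate F2. Hydrogenation over RhCl(PPh3)3 gives ethyl 3-(3-bromo-6-hydroxy-2,4-dimethoxyphenyl)propanoate F3, and lactonisation (pyridinium tosylate, toluene, reflux) returns to the route at 6.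

**Step 5.** The boron halide may ionise the tertiary C2–O1 bond; once the 5-oxygen is free, the chain could re-close on it and move the bromine from C6 to C8 of the new ring. HBr formed on quenching could also cause protodebromination. Fallback: setting out from 10, the methyl ethers are kept. Bromine–lithium exchange gives (5,7-dimethoxy-2,2-dimethylchroman-6-yl)lithium F4, and acylation with 18 gives 1-(5,7-dimethoxy-2,2-dimethylchroman-6-yl)-3-[4-methoxy-3-(methoxymethoxy)-5-(3-methylbut-2-enyl)phenyl]propan-1-one F5. BCl3 in CH2Cl2 (−78 → 0 °C) then cleaves both ketone-flanking methyl ethers through the carbonyl chelate, together with the acetal, and the route comes back at 21. The ring B methyl ether lies next to a boron-bound oxygen in this end game and the prenyl group is exposed to a Lewis acid, which is why this path is held in reserve.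

**Step 11.** Transfer of the prenyl group through its γ-carbon would give the branched 1,1-dimethylallyl isomer, and oxidative addition into the electron-rich, ortho-substituted bromide may be slow. Fallback: setting out from 17, Stille coupling with allyltributylstannane gives N-methoxy-3-[4-methoxy-3-(methoxymethoxy)-5-(prop-2-enyl)phenyl]-N-methylpropanamide F6. Cross-metathesis with 2-methylbut-2-ene and the second-generation Grubbs catalyst converts the allyl into the prenyl group and rejoins the route at 18.

**Step 12.** The hindered aryllithium may act as a base toward the α-methylene of the amide, so that proton transfer replaces addition; butylation of 19 by the 1-bromobutane formed in the exchange is a lesser concern. Fallback: setting out from 18, reduction with i-Bu2AlH (THF, −78 °C) gives 3-[4-methoxy-3-(methoxymethoxy)-5-(3-methylbut-2-enyl)phenyl]propanal F7, a far better electrophile. Addition of 19 (from 12) gives racemic 1-[5,7-bis(methoxymethoxy)-2,2-dimethylchroman-6-yl]-3-[4-methoxy-3-(methoxymethoxy)-5-(3-methylbut-2-enyl)phenyl]propan-1-ol F8, and oxidation with Dess–Martin periodinane returns to the route at 20.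

## Further compounds

F0 | step 3 | none | none
F1 | step 2 | 3-bromo-6-hydroxy-2,4-dimethoxybenzaldehyde | COc1cc(O)c(C=O)c(OC)c1Br
F2 | step 2 | ethyl (E)-3-(3-bromo-6-hydroxy-2,4-dimethoxyphenyl)prop-2-enoate | CCOC(=O)/C=C/c1c(O)cc(OC)c(Br)c1OC
F3 | step 2 | ethyl 3-(3-bromo-6-hydroxy-2,4-dimethoxyphenyl)propanoate | CCOC(=O)CCc1c(O)cc(OC)c(Br)c1OC
F4 | step 5 | (5,7-dimethoxy-2,2-dimethylchroman-6-yl)lithium | [Li]c1c(OC)cc2OC(C)(C)CCc2c1OC
F5 | step 5 | 1-(5,7-dimethoxy-2,2-dimethylchroman-6-yl)-3-[4-methoxy-3-(methoxymethoxy)-5-(3-methylbut-2-enyl)phenyl]propan-1-one | COCOc1cc(CCC(=O)c2c(OC)cc3OC(C)(C)CCc3c2OC)cc(CC=C(C)C)c1OC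
F6 | step 11 | N-methoxy-3-[4-methoxy-3-(methoxymethoxy)-5-(prop-2-enyl)phenyl]-N-methylpropanamide | COCOc1cc(CCC(=O)N(C)OC)cc(CC=C)c1OC
F7 | step 12 | 3-[4-methoxy-3-(methoxymethoxy)-5-(3-methylbut-2-enyl)phenyl]propanal | COCOc1cc(CCC=O)cc(CC=C(C)C)c1OC
F8 | step 12 | 1-[5,7-bis(methoxymethoxy)-2,2-dimethylchroman-6-yl]-3-[4-methoxy-3-(methoxymethoxy)-5-(3-methylbut-2-enyl)phenyl]propan-1-ol (racemic) | COCOc1cc(CCC(O)c2c(OCOC)cc3OC(C)(C)CCc3c2OCOC)cc(CC=C(C)C)c1OC
A1 | alternative 1 | 1-[2,6-dihydroxy-4-(2-methylbut-3-yn-2-yloxy)phenyl]-3-[3-hydroxy-4-methoxy-5-(3-methylbut-2-enyl)phenyl]propan-1-one | COc1c(O)cc(CCC(=O)c2c(O)cc(OC(C)(C)C#C)cc2O)cc1CC=C(C)C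
A2 | alternative 1 | 1-(5,7-dihydroxy-2,2-dimethyl-2H-chromen-6-yl)-3-[3-hydroxy-4-methoxy-5-(3-methylbut-2-enyl)phenyl]propan-1-one | COc1c(O)cc(CCC(=O)c2c(O)cc3OC(C)(C)C=Cc3c2O)cc1CC=C(C)C
A3 | alternative 2 | 3-[(dimethylamino)methyl]-4-hydroxy-2,6-dimethoxybenzaldehyde | CN(C)Cc1c(O)cc(OC)c(C=O)c1OC
A4 | alternative 2 | 2,6-dimethoxy-3-methylidene-4-oxocyclohexa-1,5-diene-1-carbaldehyde | C=C1C(=O)C=C(OC)C(C=O)=C1OC
A5 | alternative 2 | 2-methylprop-1-ene (isobutene) | CC(C)=C
A6 | alternative 2 | 5,7-dimethoxy-2,2-dimethylchroman-6-carbaldehyde | COc1cc2OC(C)(C)CCc2c(OC)c1C=O
A7 | alternative 3 | 7-methoxy-2,2-dimethyl-6-(trimethylsilyl)chroman-5-yl trifluoromethanesulfonate | COc1cc2OC(C)(C)CCc2c(OS(=O)(=O)C(F)(F)F)c1[Si](C)(C)C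
A8 | alternative 3 | 7-methoxy-2,2-dimethyl-5,6-didehydrochroman | COC1=CC2=C(CCC(C)(C)O2)C#C1
A9 | alternative 3 | 3-[4-methoxy-3-(methoxymethoxy)-5-(3-methylbut-2-enyl)phenyl]propanoic acid | COCOc1cc(CCC(=O)O)cc(CC=C(C)C)c1OC
A10 | alternative 3 | 1-(5-hydroxy-7-methoxy-2,2-dimethylchroman-6-yl)-3-[4-methoxy-3-(methoxymethoxy)-5-(3-methylbut-2-enyl)phenyl]propan-1-one | COc1cc2OC(C)(C)CCc2c(O)c1C(=O)CCc1cc(OCOC)c(OC)c(CC=C(C)C)c1
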